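## Plan

1. Retrosynthesis: with the three phenols masked as methoxymethyl ethers, the target is cut at the biaryl bond C5'–C2 and at the chroman bond C4'–C4a' (chroman atoms primed). Both bonds are made in one palladium/norbornene step from an aryl iodide and a benzofuran-2-yl boronate.
2. Enabling feature: the chroman methylene C4' and the benzofuran C2 sit on neighbouring carbons C4a' and C5' of the chroman benzene ring, and O1' on C8a' is meta to C5'. A 3-iodophenyl tertiary ether with a 2-bromoethyl arm can therefore be alkylated at its ortho C–H and arylated at the iodine-bearing carbon.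
3. Boronate: cut at C2–B, O1–C2 and C3=C2 back to a salicylaldehyde, and at C7–C(quaternary) back to a 4-prenyloxy-2,6-dihydroxybenzaldehyde. The Claisen rearrangement is run with the para carbon blocked by the formyl group, so the allyl group cannot travel on to a free para position.
4. Iodide: cut at the aryl O–C(quaternary) bond (copper-catalysed propargylation of monoprotected 5-iodoresorcinol) and at C–Br (semihydrogenation, hydroboration, bromination).
5. Forward order of rings: the furan ring on the phloroglucinol core (step 5), then the dihydropyran ring together with the biaryl bond (step 12), then global deprotection (step 13).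
6. Stereochemistry: the target has no stereocentre and no stereogenic double bond, so nothing has to be controlled.

Key step: step 12

Assumption: the bridgehead-methylated norbornene cocatalyst of step 12 (1-methylbicyclo[2.2.1]hept-2-ene) is taken as an auxiliary prepared separately; it contributes no atoms and is not counted among the steps.

## Route

Step 1
Reactants: 1 2,4,6-trihydroxybenzaldehyde; 2 1-bromo-3-methylbut-2-ene (prenyl bromide)
Product: 3 2,6-dihydroxy-4-[(3-methylbut-2-en-1-yl)oxy]benzaldehyde
Conditions: K2CO3 (1.1 equiv), acetone, 0 °C to rt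
Reagents that add atoms: none
Why: Williamson etherification: the C4 hydroxyl is the only one not held in a hydrogen bond to the formyl group and is the most acidic, so one equivalent of weak base and bromide should alkylate it alone and on oxygen.

Step 2
Reactants: 3 2,6-dihydroxy-4-[(3-methylbut-2-en-1-yl)oxy]benzaldehyde
Product: 5 2,4,6-trihydroxy-3-(2-methylbut-3-en-2-yl)benzaldehyde, via ortho-dienone 4 (not isolated)
Conditions: N,N-diethylaniline, 185 °C, sealed tube, argon
Reagents that add atoms: none
Why: Aromatic Claisen rearrangement: the [3,3] shift transfers the allyl unit with inversion to C3 (C5 is the same carbon by symmetry), dienone 4 enolises, and because the para carbon bears the formyl group an onward Cope shift cannot aromatise, which is the situation of 7-prenyloxy coumarins and flavones that give ortho-(1,1-dimethylallyl) phenols.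

Step 3
Reactants: 5 2,4,6-trihydroxy-3-(2-methylbut-3-en-2-yl)benzaldehyde
Product: 6 2-hydroxy-4,6-bis(methoxymethoxy)-3-(2-methylbut-3-en-2-yl)benzaldehyde
Conditions: MOMCl (2.2 equiv), i-Pr2NEt, CH2Cl2, 0 °C to rt
Reagents that add atoms: chloromethyl methyl ether (MOMCl), COCCl
Why: Selective methoxymethyl ether formation: the C4 and C6 hydroxyls should be alkylated while the C2 hydroxyl stays free, because it is hydrogen-bonded to the formyl group and wedged against the quaternary carbon, as in the bis-protection of the parent trihydroxybenzaldehyde.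

Step 4
Reactants: 6 2-hydroxy-4,6-bis(methoxymethoxy)-3-(2-methylbut-3-en-2-yl)benzaldehyde
Product: 7 2-(2,2-dibromoethenyl)-3,5-bis(methoxymethoxy)-6-(2-methylbut-3-en-2-yl)phenol
Conditions: CBr4, PPh3, Et3N, CH2Cl2, 0 °C
Reagents that add atoms: carbon tetrabromide, BrC(Br)(Br)Br
Why: Ramirez dibromo-olefination (first stage of the Corey–Fuchs sequence): the ylide Ph3P=CBr2 made in the flask converts the formyl group into the 1,1-dibromoalkene, and triethylamine keeps the medium from turning acidic so that the phenol can stay free and the acetals intact.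

Step 5
Reactants: 7 2-(2,2-dibromoethenyl)-3,5-bis(methoxymethoxy)-6-(2-methylbut-3-en-2-yl)phenol
Product: 8 2-bromo-4,6-bis(methoxymethoxy)-7-(2-methylbut-3-en-2-yl)-1-benzofuran
Conditions: CuI (5 mol %), K3PO4, THF, 80 °C
Reagents that add atoms: none
Why: Copper-catalysed intramolecular vinylic C–O coupling (Ullmann type) of a 2-(2,2-dibromovinyl)phenol: the phenoxide displaces one bromine to close the five-membered furan ring through the O1–C2 bond and leaves the second bromine at C2.

Step 6
Reactants: 8 2-bromo-4,6-bis(methoxymethoxy)-7-(2-methylbut-3-en-2-yl)-1-benzofuran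
Product: 10 2-[4,6-bis(methoxymethoxy)-7-(2-methylbut-3-en-2-yl)-1-benzofuran-2-yl]-4,4,5,5-tetramethyl-1,3,2-dioxaborolane, via 2-lithiobenzofuran 9 (not isolated)
Conditions: n-BuLi, THF, −78 °C; then i-PrOBpin, −78 °C to rt; aq. NH4Cl
Reagents that add atoms: 2-isopropoxy-4,4,5,5-tetramethyl-1,3,2-dioxaborolane, CC(C)OB1OC(C)(C)C(C)(C)O1
Why: Bromine–lithium exchange at C2 is faster than any deprotonation at −78 °C, and the 2-lithiobenzofuran 9 is trapped by the isopropoxyboronate with loss of isopropoxide (borylation of an organolithium).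

Step 7
Reactants: 11 5-iodobenzene-1,3-diol
Product: 12 3-iodo-5-(methoxymethoxy)phenol
Conditions: MOMCl (1.0 equiv), i-Pr2NEt, CH2Cl2/THF, 0 °C
Reagents that add atoms: chloromethyl methyl ether (MOMCl), COCCl
Why: Statistical monoprotection of a symmetric diol (bis-ether and diol are separated, the diol recycled), the acetal being chosen because it survives hot Cs2CO3 in step 12 and leaves together with the other two in step 13.

Step 8
Reactants: 12 3-iodo-5-(methoxymethoxy)phenol; 13 3-chloro-3-methylbut-1-yne
Product: 14 1-iodo-3-(methoxymethoxy)-5-[(2-methylbut-3-yn-2-yl)oxy]benzene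
Conditions: CuCl2·2H2O (1 mol %), DBU, MeCN, 0 °C
Reagents that add atoms: none
Why: Copper-catalysed propargylic etherification of a phenol with a tertiary propargylic chloride, which proceeds through a copper-stabilised propargyl cation and so forms the hindered tertiary aryl ether at 0 °C, well below the temperature at which such ethers rearrange to chromenes.

Step 9
Reactants: 14 1-iodo-3-(methoxymethoxy)-5-[(2-methylbut-3-yn-2-yl)oxy]benzene
Product: 15 1-iodo-3-(methoxymethoxy)-5-[(2-methylbut-3-en-2-yl)oxy]benzene
Conditions: H2 (1 atm), Pd/CaCO3 poisoned with Pb(OAc)2, quinoline, EtOAc, rt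
Reagents that add atoms: none
Why: Lindlar semihydrogenation: the lead- and quinoline-poisoned palladium surface reduces the terminal alkyne to the alkene and should be too deactivated to cleave the aryl C–I bond if hydrogen uptake is stopped at one equivalent.

Step 10
Reactants: 15 1-iodo-3-(methoxymethoxy)-5-[(2-methylbut-3-en-2-yl)oxy]benzene
Product: 17 3-[3-iodo-5-(methoxymethoxy)phenoxy]-3-methylbutan-1-ol, via B-alkyl-9-BBN adduct 16 (not isolated)
Conditions: 9-BBN, THF, 0 °C to rt; then NaOH aq., H2O2, 0 °C to rt
Reagents that add atoms: hydrogen peroxide, OO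
Why: Hydroboration–oxidation: the bulky borane places boron on the terminal carbon of the monosubstituted alkene next to the quaternary centre, and alkaline peroxide replaces boron by hydroxyl without touching the aryl iodide or the acetal.

Step 11
Reactants: 17 3-[3-iodo-5-(methoxymethoxy)phenoxy]-3-methylbutan-1-ol
Product: 18 1-[(4-bromo-2-methylbutan-2-yl)oxy]-3-iodo-5-(methoxymethoxy)benzene
Conditions: CBr4, PPh3, CH2Cl2, 0 °C
Reagents that add atoms: carbon tetrabromide, BrC(Br)(Br)Br
Why: Appel reaction: the primary alcohol is activated as an alkoxyphosphonium ion and displaced by bromide under neutral conditions that leave the tertiary aryl ether and the acetal untouched.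

Step 12
Reactants: 18 1-[(4-bromo-2-methylbutan-2-yl)oxy]-3-iodo-5-(methoxymethoxy)benzene; 10 2-[4,6-bis(methoxymethoxy)-7-(2-methylbut-3-en-2-yl)-1-benzofuran-2-yl]-4,4,5,5-tetramethyl-1,3,2-dioxaborolane
Product: 19 2-[7-(methoxymethoxy)-2,2-dimethyl-3,4-dihydro-2H-chromen-5-yl]-4,6-bis(methoxymethoxy)-7-(2-methylbut-3-en-2-yl)-1-benzofuran
Conditions: Pd(OAc)2 (10 mol %), tri(2-furyl)phosphine (22 mol %), 1-methylbicyclo[2.2.1]hept-2-ene (1 equiv), Cs2CO3 (3 equiv), H2O (5 equiv), MeCN (0.02 M), 85 °C; 10 (1.5 equiv)
Reagents that add atoms: none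
Why: Zerovalent palladium inserts into the C–I bond of 18, the norbornene inserts, and carbonate-assisted palladation of the ortho C–H beside the tertiary ether gives a five-membered aryl–norbornyl palladacycle, to which the tethered primary bromide adds oxidatively (tetravalent palladium) before C(sp2)–C(sp3) reductive elimination forms C4'–C4a'. This is a Catellani reaction, its closest models being ortho-alkylation of aryl iodides with Suzuki termination and the ring-forming variants with tethered alkyl halides. The dihydropyran ring (O1', C2', C3', C4', C4a', C8a') closes by intramolecular C-alkylation, formally a 6-exo-tet displacement at the CH2Br carbon. With only one ortho substituent in place, the bridgehead methyl group of the cocatalyst is what should force β-carbon elimination of the norbornene, after which the divalent arylpalladium is transmetalated by boronate 10 and reductively eliminates to C5'–C2. No stereocentre is formed. Site selectivity rests on the tether, which reaches only the ortho carbon beside its own oxygen while a palladacycle on the other side finds no electrophile at high dilution, and chemoselectivity over Heck reaction rests on fast transmetalation of the 2-benzofuranyl boronate against the neopentyl-shielded vinyl group.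

Step 13
Reactants: 19 2-[7-(methoxymethoxy)-2,2-dimethyl-3,4-dihydro-2H-chromen-5-yl]-4,6-bis(methoxymethoxy)-7-(2-methylbut-3-en-2-yl)-1-benzofuran
Product: 20 2-(7-hydroxy-2,2-dimethyl-3,4-dihydro-2H-chromen-5-yl)-7-(2-methylbut-3-en-2-yl)-1-benzofuran-4,6-diol (target)
Conditions: HCl (3 M aq.), MeOH, 45 °C
Reagents that add atoms: none
Why: Acid-catalysed transacetalisation of the three methoxymethyl ethers in methanol liberates the phenols under conditions mild enough that the monosubstituted alkene of the 1,1-dimethylallyl group should not be protonated and the chroman and benzofuran rings are inert.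

## Compound list

1 | 2,4,6-trihydroxybenzaldehyde | O=Cc1c(O)cc(O)cc1O | starting material
2 | 1-bromo-3-methylbut-2-ene (prenyl bromide) | CC(C)=CCBr | starting material
3 | 2,6-dihydroxy-4-[(3-methylbut-2-en-1-yl)oxy]benzaldehyde | O=Cc1c(O)cc(OCC=C(C)C)cc1O | intermediate
4 | 2,6-dihydroxy-3-(2-methylbut-3-en-2-yl)-4-oxocyclohexa-1,5-diene-1-carbaldehyde (racemic ortho-dienone) | O=CC1=C(O)C(C(C)(C)C=C)C(=O)C=C1O | intermediate
5 | 2,4,6-trihydroxy-3-(2-methylbut-3-en-2-yl)benzaldehyde | O=Cc1c(O)cc(O)c(C(C)(C)C=C)c1O | intermediate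
6 | 2-hydroxy-4,6-bis(methoxymethoxy)-3-(2-methylbut-3-en-2-yl)benzaldehyde | O=Cc1c(OCOC)cc(OCOC)c(C(C)(C)C=C)c1O | intermediate
7 | 2-(2,2-dibromoethenyl)-3,5-bis(methoxymethoxy)-6-(2-methylbut-3-en-2-yl)phenol | BrC(Br)=Cc1c(OCOC)cc(OCOC)c(C(C)(C)C=C)c1O | intermediate
8 | 2-bromo-4,6-bis(methoxymethoxy)-7-(2-methylbut-3-en-2-yl)-1-benzofuran | C=CC(C)(C)c1c(OCOC)cc(OCOC)c2cc(Br)oc12 | intermediate
9 | [4,6-bis(methoxymethoxy)-7-(2-methylbut-3-en-2-yl)-1-benzofuran-2-yl]lithium | [Li]c1cc2c(OCOC)cc(OCOC)c(C(C)(C)C=C)c2o1 | intermediate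
10 | 2-[4,6-bis(methoxymethoxy)-7-(2-methylbut-3-en-2-yl)-1-benzofuran-2-yl]-4,4,5,5-tetramethyl-1,3,2-dioxaborolane | C=CC(C)(C)c1c(OCOC)cc(OCOC)c2cc(B3OC(C)(C)C(C)(C)O3)oc12 | intermediate
11 | 5-iodobenzene-1,3-diol | Oc1cc(O)cc(I)c1 | starting material
12 | 3-iodo-5-(methoxymethoxy)phenol | COCOc1cc(O)cc(I)c1 | intermediate
13 | 3-chloro-3-methylbut-1-yne | C#CC(C)(C)Cl | starting material
14 | 1-iodo-3-(methoxymethoxy)-5-[(2-methylbut-3-yn-2-yl)oxy]benzene | C#CC(C)(C)Oc1cc(I)cc(OCOC)c1 | intermediate
15 | 1-iodo-3-(methoxymethoxy)-5-[(2-methylbut-3-en-2-yl)oxy]benzene | C=CC(C)(C)Oc1cc(I)cc(OCOC)c1 | intermediate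
16 | 9-{3-[3-iodo-5-(methoxymethoxy)phenoxy]-3-methylbutyl}-9-borabicyclo[3.3.1]nonane | COCOc1cc(I)cc(OC(C)(C)CCB2C3CCCC2CCC3)c1 | intermediate
17 | 3-[3-iodo-5-(methoxymethoxy)phenoxy]-3-methylbutan-1-ol | COCOc1cc(I)cc(OC(C)(C)CCO)c1 | intermediate
18 | 1-[(4-bromo-2-methylbutan-2-yl)oxy]-3-iodo-5-(methoxymethoxy)benzene | COCOc1cc(I)cc(OC(C)(C)CCBr)c1 | intermediate
19 | 2-[7-(methoxymethoxy)-2,2-dimethyl-3,4-dihydro-2H-chromen-5-yl]-4,6-bis(methoxymethoxy)-7-(2-methylbut-3-en-2-yl)-1-benzofuran | C=CC(C)(C)c1c(OCOC)cc(OCOC)c2cc(-c3cc(OCOC)cc4c3CCC(C)(C)O4)oc12 | intermediate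
20 | 2-(7-hydroxy-2,2-dimethyl-3,4-dihydro-2H-chromen-5-yl)-7-(2-methylbut-3-en-2-yl)-1-benzofuran-4,6-diol | C=CC(C)(C)c1c(O)cc(O)c2cc(-c3cc(O)cc4c3CCC(C)(C)O4)oc12 | target

## Step count and risks

Total step count: 13. Longest linear sequence: 8 steps (steps 1 to 6, then 12 and 13).

Steps most likely to fail:

1. Step 12. Once the dihydropyran ring has closed, the aryl–norbornyl palladium species still has an open ortho C–H. A second palladation, followed by collapse onto the norbornyl carbon or by alkylation with the bromide of a second molecule, may overtake norbornene extrusion. Ipso coupling before any alkylation and protodeboronation of the 2-benzofuranyl boronate in hot aqueous carbonate are further losses.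
   Fallback: the two bonds are made in separate operations, setting out from boronate 10 and returning at 19. Commercial phloroglucinol is condensed with 2-methylbut-3-en-2-ol under acid catalysis (Amberlyst 15, THF, 65 °C) to 2,2-dimethyl-3,4-dihydro-2H-chromene-5,7-diol F1; every ring carbon of the symmetric triol gives the same chroman. The less hindered C7 hydroxyl is protected (MOMCl, i-Pr2NEt, CH2Cl2) to give 7-(methoxymethoxy)-2,2-dimethyl-3,4-dihydro-2H-chromen-5-ol F2, the C5-protected isomer being removed by chromatography. Triflation (Tf2O, pyridine, CH2Cl2, 0 °C) gives 7-(methoxymethoxy)-2,2-dimethyl-3,4-dihydro-2H-chromen-5-yl trifluoromethanesulfonate F3. Suzuki–Miyaura coupling of F3 with 10 (PdCl2(dppf), K3PO4, dioxane/H2O, 80 °C) forms C5'–C2 and delivers 19.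

2. Step 2. At the rearrangement temperature the freed phenols that flank the new allyl group may add across its double bond. The allyl group may also migrate on to the formyl-bearing carbon with loss of the formyl group, and the unprotected polyphenol may degrade.
   Fallback: the quaternary carbon is installed by cross-coupling instead of sigmatropic rearrangement, setting out from 1 and returning at 6. Bis-protection of 1 (MOMCl 2.1 equiv, i-Pr2NEt, CH2Cl2) gives 2-hydroxy-4,6-bis(methoxymethoxy)benzaldehyde F4. Iodination ortho to the free phenol (N-iodosuccinimide, CH2Cl2, 0 °C) gives 2-hydroxy-3-iodo-4,6-bis(methoxymethoxy)benzaldehyde F5. Suzuki–Miyaura coupling of F5 with 3-methylbut-2-en-1-ylboronic acid pinacol ester (Pd(OAc)2 with a bulky dialkylbiarylphosphine selected for bond formation at the γ-carbon of the allyl unit, K3PO4, THF/H2O, 40 °C) gives 6.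

3. Step 4. The olefination may be slow on a hydrogen-bonded, doubly ortho-substituted, electron-rich aldehyde, and the phosphorus bromide by-products may strip methoxymethyl groups or brominate the free phenol.
   Fallback: the furan ring is built under basic conditions and the boron introduced by deprotonation, setting out from 6 and returning at 10. Heating 6 with ethyl bromoacetate and K2CO3 in DMF (90 °C) should effect O-alkylation and intramolecular Knoevenagel-type condensation to ethyl 4,6-bis(methoxymethoxy)-7-(2-methylbut-3-en-2-yl)-1-benzofuran-2-carboxylate F6. Saponification (LiOH, THF/H2O) gives 4,6-bis(methoxymethoxy)-7-(2-methylbut-3-en-2-yl)-1-benzofuran-2-carboxylic acid F7. Copper-mediated protodecarboxylation (Cu2O, 1,10-phenanthroline, NMP/quinoline, 170 °C) gives 4,6-bis(methoxymethoxy)-7-(2-methylbut-3-en-2-yl)-1-benzofuran F8. Kinetic lithiation of F8 at C2 (n-BuLi, THF, −78 °C) gives 9, which is borylated with i-PrOBpin as in step 6 to give 10.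

## Further compounds

F1 | step 12 | 2,2-dimethyl-3,4-dihydro-2H-chromene-5,7-diol | CC1(C)CCc2c(O)cc(O)cc2O1
F2 | step 12 | 7-(methoxymethoxy)-2,2-dimethyl-3,4-dihydro-2H-chromen-5-ol | CC1(C)CCc2c(O)cc(OCOC)cc2O1
F3 | step 12 | 7-(methoxymethoxy)-2,2-dimethyl-3,4-dihydro-2H-chromen-5-yl trifluoromethanesulfonate | CC1(C)CCc2c(OS(=O)(=O)C(F)(F)F)cc(OCOC)cc2O1
F4 | step 2 | 2-hydroxy-4,6-bis(methoxymethoxy)benzaldehyde | O=Cc1c(O)cc(OCOC)cc1OCOC
F5 | step 2 | 2-hydroxy-3-iodo-4,6-bis(methoxymethoxy)benzaldehyde | O=Cc1c(O)c(I)c(OCOC)cc1OCOC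
F6 | step 4 | ethyl 4,6-bis(methoxymethoxy)-7-(2-methylbut-3-en-2-yl)-1-benzofuran-2-carboxylate | CCOC(=O)c1cc2c(OCOC)cc(OCOC)c(C(C)(C)C=C)c2o1
F7 | step 4 | 4,6-bis(methoxymethoxy)-7-(2-methylbut-3-en-2-yl)-1-benzofuran-2-carboxylic acid | OC(=O)c1cc2c(OCOC)cc(OCOC)c(C(C)(C)C=C)c2o1
F8 | step 4 | 4,6-bis(methoxymethoxy)-7-(2-methylbut-3-en-2-yl)-1-benzofuran | C=CC(C)(C)c1c(OCOC)cc(OCOC)c2ccoc12
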